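**Retrosynthetic overview**
1. Target 17 ⇐ oxolane diol 14 by acetylation of the tertiary OH, with the primary OH masked transiently and the phenol acetate removed last.
2. Oxolane ring (the only ring of the target, closed last) ⇐ acyclic triol 13 by oxidative C7–H to C7–O9' closure through an O-methyl quinone methide cation, the counterpart of the 9'-OH/quinone methide closure of lignan biosynthesis.
3. Triol ⇐ dioxolanone 11 by global hydride reduction; the quaternary carbinol C8' ⇐ benzylation of a tert-butyl dioxolanone enolate with bromide 3.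
4. C8 ⇐ anti-selective benzylation of the dianion of dimethyl (S)-malate 4 with bromide 5.
5. Ring order: auxiliary dioxolanone (step 5, destroyed in step 7), then the oxolane (step 9).

Assumption: lignan locants are used in the Why lines (C7, C8, C9 for the dimethoxyphenyl C3 unit; C7', C8', C9' for the guaiacyl unit); 1, 4 and 5 are purchased.

**Step 1**
Reactants: 1 vanillyl alcohol
Product: 2 4-(hydroxymethyl)-2-methoxyphenyl 2,2-dimethylpropanoate
Conditions: t-BuCOCl (1.05 equiv), NaOH (1.1 equiv), H2O–CH2Cl2, 0 °C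
Reagents that add atoms: pivaloyl chloride, CC(C)(C)C(Cl)=O
Why: Schotten–Baumann acylation, in which only the phenoxide (not the benzylic alcohol) is acylated; the pivalate survives the later enolate step and is cleaved by LiAlH4.

**Step 2**
Reactants: 2 4-(hydroxymethyl)-2-methoxyphenyl 2,2-dimethylpropanoate
Product: 3 4-(bromomethyl)-2-methoxyphenyl 2,2-dimethylpropanoate
Conditions: PBr3 (0.4 equiv), Et2O, 0 °C
Reagents that add atoms: phosphorus tribromide, BrP(Br)Br
Why: PBr3 bromination of an activated benzylic alcohol; the acylated phenol cannot form a quinone methide, so the bromide is stable.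

**Step 3**
Reactants: 4 dimethyl (S)-malate; 5 3,4-dimethoxybenzyl bromide
Product: 7 dimethyl (2S,3R)-2-hydroxy-3-[(3,4-dimethoxyphenyl)methyl]butanedioate, via dilithium alkoxide enolate 6 (not isolated)
Conditions: LiN(SiMe3)2 (2.1 equiv), THF, −78 to −20 °C; then 5, −78 to −10 °C; NH4Cl work-up
Reagents that add atoms: none
Why: Fráter–Seebach alkylation, in which the chelated alkoxide enolate is benzylated anti to the alkoxide substituent to give the (2S,3R) product (about 9:1, minor epimer removed by chromatography), which sets C8.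

**Step 4**
Reactants: 7 dimethyl (2S,3R)-2-hydroxy-3-[(3,4-dimethoxyphenyl)methyl]butanedioate
Product: 8 (2S,3R)-2-hydroxy-3-[(3,4-dimethoxyphenyl)methyl]butanedioic acid
Conditions: LiOH·H2O (3 equiv), THF–H2O, 0 °C to rt; then 1 M HCl
Reagents that add atoms: lithium hydroxide, [Li+].[OH-]
Why: ester saponification under mild conditions; once the carboxylates form, the C3–H is no longer acidic enough to epimerise.

**Step 5**
Reactants: 8 (2S,3R)-2-hydroxy-3-[(3,4-dimethoxyphenyl)methyl]butanedioic acid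
Product: 9 (2R)-2-[(2S,4S)-2-tert-butyl-5-oxo-1,3-dioxolan-4-yl]-3-(3,4-dimethoxyphenyl)propanoic acid
Conditions: t-BuCHO (2 equiv), TsOH·H2O (cat.), CH2Cl2, reflux, water separator; crystallisation
Reagents that add atoms: pivalaldehyde, CC(C)(C)C=O
Why: acid-catalysed acetalisation of the α-hydroxy acid (Seebach dioxolanone for self-regeneration of stereocentres); the five-membered cis acetal is the thermodynamic product, so the new acetal centre (S) is set under equilibrium control.

**Step 6**
Reactants: 9 (2R)-2-[(2S,4S)-2-tert-butyl-5-oxo-1,3-dioxolan-4-yl]-3-(3,4-dimethoxyphenyl)propanoic acid; 3 4-(bromomethyl)-2-methoxyphenyl 2,2-dimethylpropanoate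
Product: 11 (2R)-2-[(2S,4S)-2-tert-butyl-4-[[4-(2,2-dimethylpropanoyloxy)-3-methoxyphenyl]methyl]-5-oxo-1,3-dioxolan-4-yl]-3-(3,4-dimethoxyphenyl)propanoic acid, via dilithium carboxylate enolate 10 (not isolated)
Conditions: LiN(SiMe3)2 (2.2 equiv), THF–DMPU, −78 °C; then 3 (1.2 equiv), −78 to −30 °C; citric acid work-up
Reagents that add atoms: none
Why: Seebach enolate alkylation with self-regeneration of the stereocentre; the planar dioxolanone enolate is benzylated on the face opposite the tert-butyl group, so the benzyl replaces H with retention and sets the quaternary carbinol C8'.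

**Step 7**
Reactants: 11 (2R)-2-[(2S,4S)-2-tert-butyl-4-[[4-(2,2-dimethylpropanoyloxy)-3-methoxyphenyl]methyl]-5-oxo-1,3-dioxolan-4-yl]-3-(3,4-dimethoxyphenyl)propanoic acid
Product: 12 (2S,3S)-3-[(3,4-dimethoxyphenyl)methyl]-2-[(4-hydroxy-3-methoxyphenyl)methyl]butane-1,2,4-triol
Conditions: LiAlH4 (6 equiv), THF, 0 °C to reflux; aqueous potassium sodium tartrate (KNaC4H4O6) work-up
Reagents that add atoms: none
Why: LiAlH4 reduction takes the acid and the dioxolanone carbonyl to primary alcohols, frees the tertiary OH, and cleaves the acetal auxiliary and the aryl pivalate; no stereocentre is touched.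

**Step 8**
Reactants: 12 (2S,3S)-3-[(3,4-dimethoxyphenyl)methyl]-2-[(4-hydroxy-3-methoxyphenyl)methyl]butane-1,2,4-triol
Product: 13 4-[(2S,3S)-3-[(3,4-dimethoxyphenyl)methyl]-2,4-dihydroxy-2-(hydroxymethyl)butyl]-2-methoxyphenyl acetate
Conditions: Ac2O (1.1 equiv), NaOH (1.1 equiv), H2O–THF, 0 °C
Reagents that add atoms: acetic anhydride, CC(=O)OC(C)=O
Why: chemoselective phenoxide acetylation in aqueous base (Schotten–Baumann type); the acetate makes the guaiacyl ring electron-poor so that only the dimethoxyphenyl side is oxidised in the next step.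

**Step 9**
Reactants: 13 4-[(2S,3S)-3-[(3,4-dimethoxyphenyl)methyl]-2,4-dihydroxy-2-(hydroxymethyl)butyl]-2-methoxyphenyl acetate
Product: 14 4-[[(3S,4R,5S)-5-(3,4-dimethoxyphenyl)-3-hydroxy-4-(hydroxymethyl)oxolan-3-yl]methyl]-2-methoxyphenyl acetate
Conditions: DDQ (1.2 equiv), 2,6-dichloropyridine (2 equiv), 4 Å molecular sieves, CH2Cl2–MeNO2 (4:1), 0 °C to rt
Reagents that add atoms: none
Why: Proposed new method: DDQ abstracts hydride from the only electron-rich benzylic CH2 (C7) to give the O-methyl p-quinone methide (benzylic oxocarbenium) cation, which only the 9'-OH can capture in a five-membered closure (the other hydroxyls would give oxetanes), and the aryl group takes the position trans to the neighbouring hydroxymethyl, setting C5 of the oxolane as S; the buffer suppresses acid-driven reopening and aryltetralin formation, and the closest known reaction type is DDQ-mediated benzylic C–H oxidative cyclisation (cross-dehydrogenative C–O coupling, as in DDQ lactonisation of 4-arylbutanoic acids).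

**Step 10**
Reactants: 14 4-[[(3S,4R,5S)-5-(3,4-dimethoxyphenyl)-3-hydroxy-4-(hydroxymethyl)oxolan-3-yl]methyl]-2-methoxyphenyl acetate
Product: 17 [(3S,4R,5S)-5-(3,4-dimethoxyphenyl)-3-[(4-hydroxy-3-methoxyphenyl)methyl]-4-(hydroxymethyl)oxolan-3-yl] acetate, via trimethylsilyl ether 15 (not isolated), via trimethylsilyl ether tertiary acetate 16 (not isolated)
Conditions: Me3SiCl (1.2 equiv), pyridine, 0 °C; then Ac2O (10 equiv), DMAP (1 equiv), 40 °C; then MeOH quench, NH4OAc, MeOH–H2O, rt
Reagents that add atoms: acetic anhydride, CC(=O)OC(C)=O; chlorotrimethylsilane, C[Si](C)(C)Cl (silicon is present in 15 and 16 only)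
Why: transient silyl protection of the primary OH, DMAP-catalysed (Steglich-type) acetylation of the tertiary OH, then neutral methanolysis that removes the silyl ether and the aryl acetate but not the hindered tertiary alkyl acetate; no stereocentre is affected.

**Compound list**
1 | vanillyl alcohol (4-(hydroxymethyl)-2-methoxyphenol) | COc1cc(CO)ccc1O | starting material
2 | 4-(hydroxymethyl)-2-methoxyphenyl 2,2-dimethylpropanoate | COc1cc(CO)ccc1OC(=O)C(C)(C)C | intermediate
3 | 4-(bromomethyl)-2-methoxyphenyl 2,2-dimethylpropanoate | COc1cc(CBr)ccc1OC(=O)C(C)(C)C | intermediate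
4 | dimethyl (S)-malate | COC(=O)C[C@H](O)C(=O)OC | starting material
5 | 3,4-dimethoxybenzyl bromide | COc1ccc(CBr)cc1OC | starting material
6 | dilithium alkoxide enolate of 4 | [Li+].[Li+].COC(=O)[C@@H]([O-])/C=C(\[O-])OC | intermediate
7 | dimethyl (2S,3R)-2-hydroxy-3-[(3,4-dimethoxyphenyl)methyl]butanedioate | COC(=O)[C@@H](O)[C@@H](Cc1ccc(OC)c(OC)c1)C(=O)OC | intermediate
8 | (2S,3R)-2-hydroxy-3-[(3,4-dimethoxyphenyl)methyl]butanedioic acid | OC(=O)[C@@H](O)[C@@H](Cc1ccc(OC)c(OC)c1)C(=O)O | intermediate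
9 | (2R)-2-[(2S,4S)-2-tert-butyl-5-oxo-1,3-dioxolan-4-yl]-3-(3,4-dimethoxyphenyl)propanoic acid | O=C1O[C@@H](C(C)(C)C)O[C@H]1[C@@H](Cc2ccc(OC)c(OC)c2)C(=O)O | intermediate
10 | dilithium carboxylate enolate of 9 | [Li+].[Li+].[O-]C1=C([C@@H](Cc2ccc(OC)c(OC)c2)C([O-])=O)O[C@H](C(C)(C)C)O1 | intermediate
11 | (2R)-2-[(2S,4S)-2-tert-butyl-4-[[4-(2,2-dimethylpropanoyloxy)-3-methoxyphenyl]methyl]-5-oxo-1,3-dioxolan-4-yl]-3-(3,4-dimethoxyphenyl)propanoic acid | O=C1O[C@@H](C(C)(C)C)O[C@@]1(Cc2ccc(OC(=O)C(C)(C)C)c(OC)c2)[C@@H](Cc3ccc(OC)c(OC)c3)C(=O)O | intermediate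
12 | (2S,3S)-3-[(3,4-dimethoxyphenyl)methyl]-2-[(4-hydroxy-3-methoxyphenyl)methyl]butane-1,2,4-triol | COc1cc(C[C@@](O)(CO)[C@H](CO)Cc2ccc(OC)c(OC)c2)ccc1O | intermediate
13 | 4-[(2S,3S)-3-[(3,4-dimethoxyphenyl)methyl]-2,4-dihydroxy-2-(hydroxymethyl)butyl]-2-methoxyphenyl acetate | COc1cc(C[C@@](O)(CO)[C@H](CO)Cc2ccc(OC)c(OC)c2)ccc1OC(C)=O | intermediate
14 | 4-[[(3S,4R,5S)-5-(3,4-dimethoxyphenyl)-3-hydroxy-4-(hydroxymethyl)oxolan-3-yl]methyl]-2-methoxyphenyl acetate | COc1cc(C[C@@]2(O)CO[C@H](c3ccc(OC)c(OC)c3)[C@H]2CO)ccc1OC(C)=O | intermediate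
15 | 4-[[(3S,4R,5S)-5-(3,4-dimethoxyphenyl)-3-hydroxy-4-[(trimethylsilyloxy)methyl]oxolan-3-yl]methyl]-2-methoxyphenyl acetate | COc1cc(C[C@@]2(O)CO[C@H](c3ccc(OC)c(OC)c3)[C@H]2CO[Si](C)(C)C)ccc1OC(C)=O | intermediate
16 | [(3S,4R,5S)-3-[(4-acetyloxy-3-methoxyphenyl)methyl]-5-(3,4-dimethoxyphenyl)-4-[(trimethylsilyloxy)methyl]oxolan-3-yl] acetate | COc1cc(C[C@@]2(OC(C)=O)CO[C@H](c3ccc(OC)c(OC)c3)[C@H]2CO[Si](C)(C)C)ccc1OC(C)=O | intermediate
17 | [(3S,4R,5S)-5-(3,4-dimethoxyphenyl)-3-[(4-hydroxy-3-methoxyphenyl)methyl]-4-(hydroxymethyl)oxolan-3-yl] acetate | COc1cc(C[C@@]2(OC(C)=O)CO[C@H](c3ccc(OC)c(OC)c3)[C@H]2CO)ccc1O | target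

**Step count and risks**
Total step count: 10. Longest linear sequence: 8 (steps 3 to 10, from dimethyl (S)-malate); the bromide branch (steps 1 and 2) joins at step 6.

Most likely to fail, first: step 9. The product's own benzylic ether C–H can be oxidised further, and the cation can close onto the guaiacyl ring to give an aryltetralin. The fallback sets out from 13. Constant-current anodic oxidation (graphite anode, MeOH, LiClO4, 2,6-lutidine, undivided cell) methoxylates the dimethoxyphenyl benzylic position to give 4-[(2S,3R)-3-[(3,4-dimethoxyphenyl)(methoxy)methyl]-2,4-dihydroxy-2-(hydroxymethyl)butyl]-2-methoxyphenyl acetate F1 as a mixture at the new carbon. Catalytic camphorsulfonic acid in CH2Cl2 at 0 °C then ionises the methyl ether and the 9'-OH closes the ring by the stepwise SN1 path, coming back to the route at 14.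

Second: step 6. The quaternary centre is formed on a dianion next to a bulky side chain, and conversion or diastereoselectivity may be poor. The fallback sets out from 9. BH3·SMe2 (THF, 0 °C) reduces only the carboxylic acid, and TsOH (cat.) in CH2Cl2 then closes the new alcohol onto the dioxolanone carbonyl with loss of pivalaldehyde to give (3S,4S)-4-[(3,4-dimethoxyphenyl)methyl]-3-hydroxyoxolan-2-one F2. Its dilithium alkoxide enolate (LiN(SiMe3)2, 2.2 equiv, THF–DMPU, −78 °C) is benzylated by 3 on the ring face anti to the neighbouring benzyl group to give 4-[[(3S,4S)-4-[(3,4-dimethoxyphenyl)methyl]-3-hydroxy-2-oxooxolan-3-yl]methyl]-2-methoxyphenyl 2,2-dimethylpropanoate F3. LiAlH4 in THF reduces the lactone and cleaves the pivalate, coming back to the route at 12.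

Third: step 10. The silyl ether may not survive the slow acetylation of the hindered tertiary OH, and the acetyl group could migrate to the freed primary OH. The fallback sets out from 14. Exhaustive acetylation (Ac2O, Et3N, DMAP, CH2Cl2, 40 °C) gives [(2S,3R,4S)-4-acetyloxy-4-[(4-acetyloxy-3-methoxyphenyl)methyl]-2-(3,4-dimethoxyphenyl)oxolan-3-yl]methyl acetate F4. Candida antarctica lipase B with n-BuOH in t-BuOMe at 40 °C then removes the primary and the phenolic acetate under neutral conditions (tertiary acetates are not lipase substrates), coming back to the route at 17.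

**Further compounds**
F1 | step 9 | 4-[(2S,3R)-3-[(3,4-dimethoxyphenyl)(methoxy)methyl]-2,4-dihydroxy-2-(hydroxymethyl)butyl]-2-methoxyphenyl acetate | COc1cc(C[C@@](O)(CO)[C@H](CO)C(OC)c2ccc(OC)c(OC)c2)ccc1OC(C)=O
F2 | step 6 | (3S,4S)-4-[(3,4-dimethoxyphenyl)methyl]-3-hydroxyoxolan-2-one | O=C1OC[C@H](Cc2ccc(OC)c(OC)c2)[C@@H]1O
F3 | step 6 | 4-[[(3S,4S)-4-[(3,4-dimethoxyphenyl)methyl]-3-hydroxy-2-oxooxolan-3-yl]methyl]-2-methoxyphenyl 2,2-dimethylpropanoate | O=C1OC[C@H](Cc2ccc(OC)c(OC)c2)[C@@]1(O)Cc3ccc(OC(=O)C(C)(C)C)c(OC)c3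
F4 | step 10 | [(2S,3R,4S)-4-acetyloxy-4-[(4-acetyloxy-3-methoxyphenyl)methyl]-2-(3,4-dimethoxyphenyl)oxolan-3-yl]methyl acetate | COc1cc(C[C@@]2(OC(C)=O)CO[C@H](c3ccc(OC)c(OC)c3)[C@H]2COC(C)=O)ccc1OC(C)=O
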